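## Structural features

Isodihydromaldoxin (16) is made of two benzene rings that share no carbon–carbon bond and are joined only by one ether oxygen, between C6 of ring A and C6′ of ring B. Ring A carries CO2CH3 at C1, OH at C3, OCH3 at C5 and the ether oxygen at C6 (C2 and C4 are CH). Ring B carries CO2H at C1′, OH at C2′, Cl at C3′, CH3 at C4′, H at C5′ and the ether oxygen at C6′. The target is achiral, so no stereocentres adjoin one another; the only ones in the plan are the neighbouring C1 and C6 of a saturated ring A intermediate, and both vanish on aromatization. The fragile groups are the ring A methyl ester (no hydroxide can be used to free the ring B acid), the 2,6-dioxygenated benzoic acid (it decarboxylates in hot acid), the aryl chloride (no hydrogenolysis) and the electron-rich free phenols. The real difficulty is threefold: the ether oxygen is flanked by CO2CH3 and OCH3 on ring A and by the carboxyl on ring B, so an aryl–oxygen coupling would be hindered; three phenolic oxygens and two carboxyl groups must end up differentiated; and chlorine must go to C3′, not C5′. The key step uses the fact that the C3 and C5 oxygens of ring A are meta to each other and are followed by the ether carbon C6 and the ester carbon C1. This is the pattern of a 4-aryloxy-5-(methoxycarbonyl)cyclohexane-1,3-dione, so ring A can be grown by enolate chemistry around an O–C(sp3) bond that ring B already carries.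

## Logic of the disconnections

16 to 15. The bonds cut are the O–C(CH3)3 bond of the ring B ester and the O–CH2OCH3 bond at the C2′ oxygen. Both fall to acid, which leaves the CO2CH3 of ring A alone, so the two carboxyl groups are told apart without hydroxide. The gain is that ring B is a neutral, fully masked spectator in everything before. The forward step must intercept the tert-butyl and methoxymethyl cations before they attack ring A, and must stay cold enough to avoid decarboxylation.

15 to 14 to 13 to 12. The bonds cut are O–Si at the C3 oxygen (put on, later taken off) and O–CH3 at the C5 oxygen. In 12 the two ring A phenols differ only in their surroundings: the C5 OH lies beside the bulky aryloxy group and the C3 OH lies between two CH. A bulky silyl chloride takes the C3 OH, the single remaining OH is methylated, and fluoride returns the C3 OH. The gain is that 12 needs no differentiated oxygens. The demand is a clean steric preference in the silylation and a silyl ether that survives carbonate.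

12 to 11. No skeletal bond is cut; two hydrogens (on C1 and C2) are added back, because a resorcinol is the dehydrogenation product of a cyclohexane-1,3-dione. The gain is that the aromatic ring becomes an aliphatic carbonyl-condensation problem. The oxidant must remove H2 without expelling the aryloxide from C6 and without touching ring B or its acid-labile groups.

11 to 7 plus 8. The bonds cut are C6–C1 and C4–C5. C6–C1 is a Michael bond between the aryloxyacetate α-carbon of 7 and the alkene carbon of 8 that is β to the ketone. C4–C5 is a Claisen bond between the methyl group of that ketone and the acetate carbonyl. The gain is large: ring A comes from a two-carbon piece already on the ring B oxygen and a purchasable four-carbon piece, and the hindered aryl–O–aryl bond is never made on an arene. The forward step needs regioselective conjugate addition, then proton transfer and six-ring closure faster than β-elimination of the ring B aryloxide, with ring B inert to the amide base.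

7 to 6 to 3 plus 4. The bonds cut are O–CH2OCH3 at the C2′ oxygen and O–CH2CO2CH3 at the C6′ oxygen, both simple phenol O-alkylations. The gain is a chlorinated dihydroxybenzoate, 3, with no side chain. The demand falls on the first alkylation: the two phenols of 3 must be told apart. This is done through the bis-phenoxide 5, in which the oxygen remote from chlorine is both the more basic and the less shielded. A monoanion would instead sit mainly on the more acidic oxygen next to chlorine, so full double deprotonation is required.

3 to 2 to 1. The bonds cut are C3′–Cl and the ester O–C(CH3)3. The chlorine is introduced while the ring still has a mirror plane, so the two open positions of 2 are equivalent and only one monochloride can form; this removes the ortho/para question that arises if chlorination follows desymmetrization. Esterification comes first because the free acid is prone to decarboxylation and ipso attack. The forward steps must stop at monochlorination and must esterify a hindered acid without heat and without alkylating the phenols.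

## Other disconnections considered

Alternative 1: Ring B would be cut at C4′–C5′ and C1′–C6′. The two-carbon unit C5′–C6′ would come from the ethynyl ether of ring A, methyl 2-(ethynyloxy)-3-methoxy-5-[(4-methoxybenzyl)oxy]benzoate (A1). The four-carbon unit C1′–C4′ with all its substituents would come from the pyranone tert-butyl 4-acetoxy-5-chloro-6-methyl-2-oxo-2H-pyran-3-carboxylate (A2). In the forward step the electron-rich alkyne A1 would add across C3 and C6 of the electron-poor diene A2 in an inverse-demand Diels–Alder reaction, and decarboxylative cycloreversion of the bridged lactone would leave the benzoate A3.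
- In its favour: it is convergent; ring A comes from the aromatic pool with OCH3 and OH already distinguished; Cl, CH3, oxygen and ester of ring B are fixed in A2, so no arene chlorination and no phenol differentiation on ring B arise; the polarity match (nucleophilic CH terminus of A1 to electrophilic C6 of A2) predicts the needed ortho relation of ether and ester; no redox adjustment is needed.
- Against it here: A1 needs an O–C(sp) bond on the same hindered, ester-flanked phenol oxygen, by methods that normally use alkyllithium bases hostile to CO2CH3, and aryl ethynyl ethers hydrate and oligomerize readily. A2 is tetrasubstituted and its acetoxy and methyl groups lower its diene reactivity, so long heating of a labile ynol ether would be expected. Three masking groups (acetate, 4-methoxybenzyl, tert-butyl) remain in A3.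
- Comparison: on structure it is the better plan for placing the ring B substituents, and the equal of the chosen plan in avoiding an arene–oxygen–arene coupling. On mechanism a concerted cycloaddition avoids the β-elimination threat of the anionic cascade but relies on a sluggish diene and dienophile pair. On step economy two fragments of several steps each and two deprotection operations should make the total count somewhat higher, though the longest linear sequence could be shorter.

Alternative 2: Ring B would be cut at C1′–C2′, C5′–C6′ and C2′–C3′. C2′ to C5′ would come from the vinylketene (E)-4-chloro-3-methylbuta-1,3-dien-1-one (A5), generated by photochemical Wolff rearrangement of (E)-4-chloro-1-diazo-3-methylbut-3-en-2-one (A4). C6′ and C1′ would come from the ring A alkynyl ether tert-butyl 3-{2-methoxy-6-(methoxycarbonyl)-4-[(4-methoxybenzyl)oxy]phenoxy}prop-2-ynoate (A6). In the forward step A5 and A6 would combine in a [2+2] cycloaddition; on heating, the vinylcyclobutenone would open and reclose by 6π electrocyclization and tautomerize to the phenol A7.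
- In its favour: the hexasubstituted ring B is assembled in one operation, with regiochemistry dictated by ketene and ynol ether polarity. The C2′ OH emerges free and needs no protecting group. A7 is a single acid treatment from the target, so the end-game is clearly shorter than in the chosen plan; on this point the alternative is better.
- Against it here: A6 is a push–pull alkyne whose ester lowers the nucleophilicity that the ketene cycloaddition depends on. A4 is a sensitive β-chlorovinyl diazo ketone that calls for diazoalkane chemistry. The photolysis must be run in the presence of aryl ether and benzyl ether chromophores. A6 still requires an O–C(sp) bond on the hindered ring A phenol.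
- Comparison: on structure it is better, since neither ring needs oxygen differentiation after the key step. On mechanism it is base-free and pericyclic, so the aryloxide elimination that threatens the chosen key step cannot occur, but it leans on a deactivated alkyne and on photochemistry. On step economy the total should be about equal and the longest linear sequence shorter, at the price of hazardous reagents and poorer scalability.

Alternative 3: Ring A would be cut at C3–C4, C5–C6 and C2–C3. C4 and C5 would come from methoxyethyne (A9). C3, C6, C1 and C2 would come from the ring B acid chloride tert-butyl 3-chloro-6-{[1-chloro-3-(methoxycarbonyl)-1-oxobut-3-en-2-yl]oxy}-2-(methoxymethoxy)-4-methylbenzoate (A8). In the forward step an amine base would dehydrochlorinate A8 to an aryloxy(vinyl)ketene, which would add A9 in a [2+2] step with the CH terminus on the ketene carbonyl carbon. Heating would open the cyclobutenone and close ring A by 6π electrocyclization to give A10, which is the same compound as 15 of the chosen route.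
- In its favour: like the chosen plan it brings the hindered C6–O bond in on an sp3 α-aryloxy carbonyl carbon of ring B. Ring A forms directly at the aromatic oxidation level with OCH3 at C5 and a free OH at C3. No dehydrogenation and no silylation, methylation and desilylation sequence is needed, so one step would replace steps 5 to 9; on oxygen differentiation and post-annulation step economy it is better.
- Against it here: A8 is not easily reached. It needs an α-aryloxy acid carrying a 1-(methoxycarbonyl)vinyl group on the same carbon, with acid and ester distinguished; bringing a hindered aryloxide onto such an allylic position invites SN2′ transposition. A9 is a volatile, unstable alkyne that must be made and used at once. Aryloxyketenes dimerize, and a vinylketene bearing an ester on the vinyl group is an atypical partner.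
- Comparison: on structure it is better (oxidation level and methoxyl position are built in). On mechanism it is neutral and pericyclic where the chosen step is anionic, and both depend on the α-aryloxy carbonyl unit. On step economy it could be shorter by about three steps if A8 were available in about four steps from 3, but the risk would sit in making A8 and handling A9, whereas the chosen key step uses a four-step ring B ester and a purchasable acceptor.

Key step: step 5

Remark: by ring-atom count the annulation of step 5 joins a two-carbon donor (C5–C6) to a four-carbon acceptor (C1–C4); it is a 4+2 Michael–Claisen assembly and not a 3+3 one in the strict sense, and the bonds formed are C6–C1 and C4–C5.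
Remark: 11 is written as the diketone; it should exist largely as enol tautomers and is racemic.
Remark: ring A locants C1–C6 and ring B locants C1′–C6′ of the target are used for all intermediates.

## Route

Step 1
Reactants: 1 2,6-dihydroxy-4-methylbenzoic acid
Product: 2 tert-butyl 2,6-dihydroxy-4-methylbenzoate
Conditions: O-tert-butyl-N,N'-diisopropylisourea (2.5 equiv), THF/CH2Cl2, rt
Reagents that add atoms: O-tert-butyl-N,N'-diisopropylisourea, CC(C)N=C(OC(C)(C)C)NC(C)C
Why: Isourea esterification: the strongly acidic, chelated carboxylic acid protonates the isourea and takes up the tert-butyl group, while the much less acidic phenols should stay free; neutral room-temperature conditions avoid the decarboxylation that heat or mineral acid would risk.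

Step 2
Reactants: 2 tert-butyl 2,6-dihydroxy-4-methylbenzoate
Product: 3 tert-butyl 3-chloro-2,6-dihydroxy-4-methylbenzoate
Conditions: NCS (1.0 equiv), DMF, 0 °C → rt
Reagents that add atoms: N-chlorosuccinimide, O=C1CCC(=O)N1Cl
Why: Electrophilic aromatic chlorination of a ring with a mirror plane: C3′ and C5′ are equivalent (each ortho to one OH and para to the other), so only one monochloride can form, and the first chlorine lowers the reactivity toward a second; succinimide is the only by-product, so the tert-butyl ester sees no HCl.

Step 3
Reactants: 3 tert-butyl 3-chloro-2,6-dihydroxy-4-methylbenzoate; 4 methyl bromoacetate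
Product: 6 tert-butyl 3-chloro-2-hydroxy-6-(2-methoxy-2-oxoethoxy)-4-methylbenzoate, via disodium bis-phenoxide 5 (not isolated)
Conditions: NaH (2.1 equiv), DMF, 0 °C; 4 (1.0 equiv), −20 → 0 °C; 1 M HCl on work-up
Reagents that add atoms: 4 methyl bromoacetate, COC(=O)CBr
Why: Williamson ether synthesis on the fully formed bis-phenoxide: with both oxygens ionized the site is decided by nucleophilicity alone, and the C6′ oxygen (more basic, one flank open) should outrun the C2′ oxygen (less basic and shielded by chlorine); one equivalent of 4 limits double alkylation, and the site can be confirmed by an NOE between OCH2 and H5′.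

Step 4
Reactants: 6 tert-butyl 3-chloro-2-hydroxy-6-(2-methoxy-2-oxoethoxy)-4-methylbenzoate
Product: 7 tert-butyl 3-chloro-6-(2-methoxy-2-oxoethoxy)-2-(methoxymethoxy)-4-methylbenzoate
Conditions: MOMCl (1.5 equiv), iPr2NEt (2 equiv), CH2Cl2, 0 → 40 °C
Reagents that add atoms: chloromethyl methyl ether, COCCl
Why: O-alkylation of the one remaining, chelated phenol by a small, highly reactive α-chloro ether; the methoxymethyl ether tolerates amide bases, DDQ, carbonate and fluoride, and later leaves under the same acid that cleaves the tert-butyl ester.

Step 5
Reactants: 7 tert-butyl 3-chloro-6-(2-methoxy-2-oxoethoxy)-2-(methoxymethoxy)-4-methylbenzoate; 8 methyl (E)-4-oxopent-2-enoate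
Product: 11 methyl trans-2-{[2-(tert-butoxycarbonyl)-4-chloro-3-(methoxymethoxy)-5-methylphenyl]oxy}-3,5-dioxocyclohexane-1-carboxylate (racemic), via lithium ester enolate 9 (not isolated), via Michael adduct lithium enolate 10 (not isolated)
Conditions: LiN(iPr)2 (1.05 equiv), THF, −78 °C; 8 (1.1 equiv), −78 → 0 °C; AcOH
Reagents that add atoms: 8 methyl (E)-4-oxopent-2-enoate, COC(=O)/C=C/C(C)=O
Why: LiN(iPr)2 deprotonates the OCH2 group of 7 to the chelated enolate 9, which adds to the alkene carbon of 8 that is β to the ketone and carries CO2CH3, forming C6–C1, because the ketone is the stronger activating group of the 4-oxo-enoate. Proton transfer (shuttled by the methoxide and methanol released once closure begins) converts the internal ketone enolate into the methyl-ketone enolate 10, whose CH2 attacks the α-aryloxy ester carbonyl to form C4–C5. This ring closure is a 6-exo-trig Claisen condensation; loss of methoxide and deprotonation of the acidic 1,3-dione make it irreversible, so one equivalent of base suffices. The closest known reaction type is the Michael–Claisen synthesis of cyclohexane-1,3-diones from ester or malonate enolates and methyl enones (the dimedone-type annulation). The new stereocentres C1 and C6 are both epimerizable (C6 α to the C5 carbonyl, C1 α to the ester), so they should settle under thermodynamic control in the trans, diequatorial arrangement; the product is racemic and both centres are destroyed in step 6. The step needs regioselective conjugate addition, secured by the ketone outranking the ester as acceptor. It also needs chemoselective closure: the six-membered δ-keto ester closure onto the inductively activated aryloxy ester should beat the strained five-membered closure onto the C1 ester, and the doubly ortho-substituted tert-butyl benzoate is shielded. Using only one equivalent of base and not exceeding 0 °C limits E1cB loss of the ring B aryloxide from the C1 ester enolate.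

Step 6
Reactants: 11 methyl trans-2-{[2-(tert-butoxycarbonyl)-4-chloro-3-(methoxymethoxy)-5-methylphenyl]oxy}-3,5-dioxocyclohexane-1-carboxylate
Product: 12 tert-butyl 3-chloro-6-[2,4-dihydroxy-6-(methoxycarbonyl)phenoxy]-2-(methoxymethoxy)-4-methylbenzoate
Conditions: DDQ (1.1 equiv), 1,4-dioxane, 80 °C
Reagents that add atoms: none
Why: Quinone dehydrogenation of a cyclohexane-1,3-dione to a resorcinol: hydride abstraction from C1–H of the dienol gives a cation stabilized by both ring oxygens (the σ-complex of the product), and loss of the C2 proton aromatizes; the neutral medium keeps the acetal and tert-butyl ester and offers no base for aryloxide elimination, and both stereocentres are erased.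

Step 7
Reactants: 12 tert-butyl 3-chloro-6-[2,4-dihydroxy-6-(methoxycarbonyl)phenoxy]-2-(methoxymethoxy)-4-methylbenzoate
Product: 13 tert-butyl 3-chloro-6-{2-hydroxy-6-(methoxycarbonyl)-4-[(triisopropylsilyl)oxy]phenoxy}-2-(methoxymethoxy)-4-methylbenzoate
Conditions: TIPSCl (1.05 equiv), imidazole (2 equiv), DMF, 0 °C
Reagents that add atoms: chlorotri(propan-2-yl)silane, CC(C)[Si](Cl)(C(C)C)C(C)C
Why: Sterically controlled silylation of a phenol: the C3 OH has two CH neighbours, whereas the C5 OH is ortho to the bulky aryloxy group and hydrogen-bonded to its oxygen, so the very hindered silyl chloride should take the C3 oxygen only.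

Step 8
Reactants: 13 tert-butyl 3-chloro-6-{2-hydroxy-6-(methoxycarbonyl)-4-[(triisopropylsilyl)oxy]phenoxy}-2-(methoxymethoxy)-4-methylbenzoate
Product: 14 tert-butyl 3-chloro-6-{2-methoxy-6-(methoxycarbonyl)-4-[(triisopropylsilyl)oxy]phenoxy}-2-(methoxymethoxy)-4-methylbenzoate
Conditions: MeI (3 equiv), K2CO3 (2 equiv), acetone, 40 °C
Reagents that add atoms: iodomethane, CI
Why: Williamson methylation of the only free phenol (C5 OH) with a small electrophile; the triisopropylsilyl ether resists carbonate in acetone and cannot migrate between meta oxygens, and the esters and acetal are inert.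

Step 9
Reactants: 14 tert-butyl 3-chloro-6-{2-methoxy-6-(methoxycarbonyl)-4-[(triisopropylsilyl)oxy]phenoxy}-2-(methoxymethoxy)-4-methylbenzoate
Product: 15 tert-butyl 3-chloro-6-[4-hydroxy-2-methoxy-6-(methoxycarbonyl)phenoxy]-2-(methoxymethoxy)-4-methylbenzoate
Conditions: Bu4NF (1.1 equiv), AcOH (1.1 equiv), THF, 0 °C
Reagents that add atoms: none
Why: Fluoride cleavage of the aryl silyl ether, driven by the Si–F bond; buffering with acetic acid keeps the liberated phenoxide from attacking the methyl ester, and the acetal and tert-butyl ester are untouched.

Step 10
Reactants: 15 tert-butyl 3-chloro-6-[4-hydroxy-2-methoxy-6-(methoxycarbonyl)phenoxy]-2-(methoxymethoxy)-4-methylbenzoate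
Product: 16 3-chloro-2-hydroxy-6-[4-hydroxy-2-methoxy-6-(methoxycarbonyl)phenoxy]-4-methylbenzoic acid (isodihydromaldoxin)
Conditions: CF3CO2H/CH2Cl2/H2O (10:10:1), 0 °C → rt
Reagents that add atoms: none
Why: Acidolysis: the tert-butyl ester ionizes and loses 2-methylpropene, and the methoxymethyl acetal is hydrolysed, with water present to capture the cations before they can alkylate ring A; the methyl ester, aryl chloride, methyl ether and diaryl ether are stable to the acid, and the low temperature guards against decarboxylation.

## Compound list

1 | 2,6-dihydroxy-4-methylbenzoic acid | Cc1cc(O)c(C(=O)O)c(O)c1 | starting material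
2 | tert-butyl 2,6-dihydroxy-4-methylbenzoate | Cc1cc(O)c(C(=O)OC(C)(C)C)c(O)c1 | intermediate
3 | tert-butyl 3-chloro-2,6-dihydroxy-4-methylbenzoate | Cc1cc(O)c(C(=O)OC(C)(C)C)c(O)c1Cl | intermediate
4 | methyl bromoacetate | COC(=O)CBr | starting material
5 | disodium 2-(tert-butoxycarbonyl)-4-chloro-5-methylbenzene-1,3-diolate (bis-phenoxide of 3) | [Na+].[Na+].Cc1cc([O-])c(C(=O)OC(C)(C)C)c([O-])c1Cl | intermediate (not isolated)
6 | tert-butyl 3-chloro-2-hydroxy-6-(2-methoxy-2-oxoethoxy)-4-methylbenzoate | COC(=O)COc1cc(C)c(Cl)c(O)c1C(=O)OC(C)(C)C | intermediate
7 | tert-butyl 3-chloro-6-(2-methoxy-2-oxoethoxy)-2-(methoxymethoxy)-4-methylbenzoate | COC(=O)COc1cc(C)c(Cl)c(OCOC)c1C(=O)OC(C)(C)C | intermediate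
8 | methyl (E)-4-oxopent-2-enoate | COC(=O)/C=C/C(C)=O | starting material
9 | lithium enolate of 7 (enolate oxygen and aryloxy oxygen cis, chelating lithium) | [Li+].[O-]/C(OC)=C\Oc1cc(C)c(Cl)c(OCOC)c1C(=O)OC(C)(C)C | intermediate (not isolated)
10 | lithium enolate at the methyl ketone of dimethyl 2-{[2-(tert-butoxycarbonyl)-4-chloro-3-(methoxymethoxy)-5-methylphenyl]oxy}-3-(2-oxopropyl)butanedioate (both diastereomers, racemic) | [Li+].[O-]C(=C)CC(C(=O)OC)C(Oc1cc(C)c(Cl)c(OCOC)c1C(=O)OC(C)(C)C)C(=O)OC | intermediate (not isolated)
11 | methyl trans-2-{[2-(tert-butoxycarbonyl)-4-chloro-3-(methoxymethoxy)-5-methylphenyl]oxy}-3,5-dioxocyclohexane-1-carboxylate (racemic; (1S,2R) enantiomer drawn) | COC(=O)[C@H]1CC(=O)CC(=O)[C@@H]1Oc1cc(C)c(Cl)c(OCOC)c1C(=O)OC(C)(C)C | intermediate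
12 | tert-butyl 3-chloro-6-[2,4-dihydroxy-6-(methoxycarbonyl)phenoxy]-2-(methoxymethoxy)-4-methylbenzoate | COC(=O)c1cc(O)cc(O)c1Oc1cc(C)c(Cl)c(OCOC)c1C(=O)OC(C)(C)C | intermediate
13 | tert-butyl 3-chloro-6-{2-hydroxy-6-(methoxycarbonyl)-4-[(triisopropylsilyl)oxy]phenoxy}-2-(methoxymethoxy)-4-methylbenzoate | COC(=O)c1cc(O[Si](C(C)C)(C(C)C)C(C)C)cc(O)c1Oc1cc(C)c(Cl)c(OCOC)c1C(=O)OC(C)(C)C | intermediate
14 | tert-butyl 3-chloro-6-{2-methoxy-6-(methoxycarbonyl)-4-[(triisopropylsilyl)oxy]phenoxy}-2-(methoxymethoxy)-4-methylbenzoate | COC(=O)c1cc(O[Si](C(C)C)(C(C)C)C(C)C)cc(OC)c1Oc1cc(C)c(Cl)c(OCOC)c1C(=O)OC(C)(C)C | intermediate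
15 | tert-butyl 3-chloro-6-[4-hydroxy-2-methoxy-6-(methoxycarbonyl)phenoxy]-2-(methoxymethoxy)-4-methylbenzoate | COC(=O)c1cc(O)cc(OC)c1Oc1cc(C)c(Cl)c(OCOC)c1C(=O)OC(C)(C)C | intermediate
16 | 3-chloro-2-hydroxy-6-[4-hydroxy-2-methoxy-6-(methoxycarbonyl)phenoxy]-4-methylbenzoic acid (isodihydromaldoxin) | COC(=O)c1cc(O)cc(OC)c1Oc1cc(C)c(Cl)c(O)c1C(=O)O | target

## Step count and least certain steps

Total: 10 steps. Longest linear sequence: 10 steps (1 to 16); 4 and 8 are purchased.

Step 5 (key step). The most likely failures are processes that consume the enolate or the adduct before the ring closes. One is proton transfer from the acidic methyl ketone of 8 to enolate 9, or carbonyl addition instead of conjugate addition. The other, after the Michael addition, is E1cB expulsion of the ring B aryloxide from the C1 ester enolate, which competes with the proton transfer that the Claisen closure needs. The fallback separates the two bond formations. It sets out from 7, which is converted with LiN(iPr)2 and Me3SiCl into the silyl ketene acetal tert-butyl 3-chloro-6-{[(Z)-2-methoxy-2-(trimethylsilyloxy)ethenyl]oxy}-2-(methoxymethoxy)-4-methylbenzoate F1. A Mukaiyama–Michael addition of F1 to 8 under neutral Lewis-base catalysis (LiOAc in DMF) would form C6–C1 without a basic enolate and, after hydrolytic work-up, give the keto diester dimethyl 2-{[2-(tert-butoxycarbonyl)-4-chloro-3-(methoxymethoxy)-5-methylphenyl]oxy}-3-(2-oxopropyl)butanedioate F2. A separate Claisen closure of F2 with KOtBu (one equivalent, THF, −40 → 0 °C) would then form C4–C5 and return to the route at 11.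

Step 3. The risk is loss of site control in the alkylation. If double deprotonation is incomplete, reaction through the monoanion would favour the more acidic oxygen next to chlorine and give the regioisomeric ether; a second alkylation is the other possible leak. The fallback replaces selection by nucleophilicity with selection by size and sets out from 3. Silylation with TIPSCl and imidazole should take the less hindered C6′ oxygen and give tert-butyl 3-chloro-2-hydroxy-4-methyl-6-[(triisopropylsilyl)oxy]benzoate F3. MOMCl and iPr2NEt would then cap the C2′ oxygen to give tert-butyl 3-chloro-2-(methoxymethoxy)-4-methyl-6-[(triisopropylsilyl)oxy]benzoate F4. Bu4NF would free the C6′ oxygen to give tert-butyl 3-chloro-6-hydroxy-2-(methoxymethoxy)-4-methylbenzoate F5. Alkylation of this single phenol with 4 and K2CO3 in acetone would come back to the route at 7.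

Step 6. The risk is sluggish hydride abstraction, because C1 carries an ester that destabilizes the developing cation. Forcing the reaction would favour elimination of the ring B phenol (which aromatizes ring A without its ether oxygen) or over-oxidation of the resorcinol. The fallback activates the dione first and sets out from 11. Silylation with Me3SiCl and Et3N, then LiN(SiMe3)2 and Me3SiCl, would give the bis-silyl dienol ether methyl 2-{[2-(tert-butoxycarbonyl)-4-chloro-3-(methoxymethoxy)-5-methylphenyl]oxy}-3,5-bis[(trimethylsilyl)oxy]cyclohexa-2,4-diene-1-carboxylate F6 (racemic; its double-bond isomer would serve equally). This electron-rich diene should be dehydrogenated by DDQ at 0 °C, or by stoichiometric Pd(OAc)2 in the manner of a Saegusa–Ito oxidation, to the bis-silyl ether tert-butyl 3-chloro-6-{2-(methoxycarbonyl)-4,6-bis[(trimethylsilyl)oxy]phenoxy}-2-(methoxymethoxy)-4-methylbenzoate F7. Mild aqueous acid would cleave the labile silyl ethers and return to the route at 12.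

Step 10. The risk is electrophilic alkylation of ring A, whose free phenol activates C2 and C4, by the methoxymethyl cation, formaldehyde or the tert-butyl cation; warming would add decarboxylation. The fallback changes the order of unmasking so that ring A is shielded during the acid step, and sets out from 14. The same acid treatment applied to 14 would give 3-chloro-2-hydroxy-6-{2-methoxy-6-(methoxycarbonyl)-4-[(triisopropylsilyl)oxy]phenoxy}-4-methylbenzoic acid F8, in which the bulky silyl ether blocks both activated positions. Fluoride (HF·pyridine in THF, or buffered Bu4NF) would then remove the silyl group and come back to the route at 16.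

## Further compounds

F1 | step 5 | tert-butyl 3-chloro-6-{[(Z)-2-methoxy-2-(trimethylsilyloxy)ethenyl]oxy}-2-(methoxymethoxy)-4-methylbenzoate | C[Si](C)(C)O/C(OC)=C\Oc1cc(C)c(Cl)c(OCOC)c1C(=O)OC(C)(C)C
F2 | step 5 | dimethyl 2-{[2-(tert-butoxycarbonyl)-4-chloro-3-(methoxymethoxy)-5-methylphenyl]oxy}-3-(2-oxopropyl)butanedioate (mixture of diastereomers, racemic) | COC(=O)C(CC(C)=O)C(Oc1cc(C)c(Cl)c(OCOC)c1C(=O)OC(C)(C)C)C(=O)OC
F3 | step 3 | tert-butyl 3-chloro-2-hydroxy-4-methyl-6-[(triisopropylsilyl)oxy]benzoate | Cc1cc(O[Si](C(C)C)(C(C)C)C(C)C)c(C(=O)OC(C)(C)C)c(O)c1Cl
F4 | step 3 | tert-butyl 3-chloro-2-(methoxymethoxy)-4-methyl-6-[(triisopropylsilyl)oxy]benzoate | Cc1cc(O[Si](C(C)C)(C(C)C)C(C)C)c(C(=O)OC(C)(C)C)c(OCOC)c1Cl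
F5 | step 3 | tert-butyl 3-chloro-6-hydroxy-2-(methoxymethoxy)-4-methylbenzoate | Cc1cc(O)c(C(=O)OC(C)(C)C)c(OCOC)c1Cl
F6 | step 6 | methyl 2-{[2-(tert-butoxycarbonyl)-4-chloro-3-(methoxymethoxy)-5-methylphenyl]oxy}-3,5-bis[(trimethylsilyl)oxy]cyclohexa-2,4-diene-1-carboxylate (racemic) | COC(=O)C1CC(O[Si](C)(C)C)=CC(O[Si](C)(C)C)=C1Oc1cc(C)c(Cl)c(OCOC)c1C(=O)OC(C)(C)C
F7 | step 6 | tert-butyl 3-chloro-6-{2-(methoxycarbonyl)-4,6-bis[(trimethylsilyl)oxy]phenoxy}-2-(methoxymethoxy)-4-methylbenzoate | COC(=O)c1cc(O[Si](C)(C)C)cc(O[Si](C)(C)C)c1Oc1cc(C)c(Cl)c(OCOC)c1C(=O)OC(C)(C)C
F8 | step 10 | 3-chloro-2-hydroxy-6-{2-methoxy-6-(methoxycarbonyl)-4-[(triisopropylsilyl)oxy]phenoxy}-4-methylbenzoic acid | COC(=O)c1cc(O[Si](C(C)C)(C(C)C)C(C)C)cc(OC)c1Oc1cc(C)c(Cl)c(O)c1C(=O)O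
A1 | alternative 1 | methyl 2-(ethynyloxy)-3-methoxy-5-[(4-methoxybenzyl)oxy]benzoate | COC(=O)c1cc(OCc2ccc(OC)cc2)cc(OC)c1OC#C
A2 | alternative 1 | tert-butyl 4-acetoxy-5-chloro-6-methyl-2-oxo-2H-pyran-3-carboxylate | CC(=O)Oc1c(Cl)c(C)oc(=O)c1C(=O)OC(C)(C)C
A3 | alternative 1 | tert-butyl 2-acetoxy-3-chloro-6-{2-methoxy-6-(methoxycarbonyl)-4-[(4-methoxybenzyl)oxy]phenoxy}-4-methylbenzoate | COC(=O)c1cc(OCc2ccc(OC)cc2)cc(OC)c1Oc1cc(C)c(Cl)c(OC(C)=O)c1C(=O)OC(C)(C)C
A4 | alternative 2 | (E)-4-chloro-1-diazo-3-methylbut-3-en-2-one | [N-]=[N+]=CC(=O)/C(C)=C/Cl
A5 | alternative 2 | (E)-4-chloro-3-methylbuta-1,3-dien-1-one | O=C=C/C(C)=C/Cl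
A6 | alternative 2 | tert-butyl 3-{2-methoxy-6-(methoxycarbonyl)-4-[(4-methoxybenzyl)oxy]phenoxy}prop-2-ynoate | COC(=O)c1cc(OCc2ccc(OC)cc2)cc(OC)c1OC#CC(=O)OC(C)(C)C
A7 | alternative 2 | tert-butyl 3-chloro-2-hydroxy-6-{2-methoxy-6-(methoxycarbonyl)-4-[(4-methoxybenzyl)oxy]phenoxy}-4-methylbenzoate | COC(=O)c1cc(OCc2ccc(OC)cc2)cc(OC)c1Oc1cc(C)c(Cl)c(O)c1C(=O)OC(C)(C)C
A8 | alternative 3 | tert-butyl 3-chloro-6-{[1-chloro-3-(methoxycarbonyl)-1-oxobut-3-en-2-yl]oxy}-2-(methoxymethoxy)-4-methylbenzoate (racemic) | COC(=O)C(=C)C(Oc1cc(C)c(Cl)c(OCOC)c1C(=O)OC(C)(C)C)C(Cl)=O
A9 | alternative 3 | methoxyethyne | COC#C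
A10 | alternative 3 | tert-butyl 3-chloro-6-[4-hydroxy-2-methoxy-6-(methoxycarbonyl)phenoxy]-2-(methoxymethoxy)-4-methylbenzoate | COC(=O)c1cc(O)cc(OC)c1Oc1cc(C)c(Cl)c(OCOC)c1C(=O)OC(C)(C)C
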